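The trap with a small sample is to read fallen substrate as target: by 2.50 min the red run has lost 38.8% of its substrate, yet target holds 16.6%.

| setting | red | ochre | flask |
|---|---|---|---|
| substrate | 0.050 M | 0.075 M | 0.10 M |
| acid | 1 mM | 1 mM | 1.00 mM |
| scavenger | 1.5 equiv | 1.5 equiv | 1.50 equiv |
| remark | run made earlier | run made earlier |  |
| time |  |  | 12 min |
- red (time / min: substrate / %, target / %): 2.50: 61.2, 16.6; 5.00: 42.5, 27.4; 8.00: 31.3, 35.2; 10.0: 26.1, 38.9
- ochre (time / min: substrate / %, target / %): 1.33: 71.7, 9.4; 3.00: 51.8, 17.5; 6.00: 33.7, 27.2; 10.0: 22.5, 35.5

(each reading ± 0.3 percentage points)
1. part of the substrate that has reacted at 12 min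
2. pH of the solution at 12 min
- acid is the free proton; pH is minus the decimal logarithm of its molar concentration
- the numbers in the tables scatter by 0.3 percentage points (one standard deviation)
- what has gone from substrate into another species counts as reacted, even if it can come back

Is target's step the same in both runs? Target per mean substrate and minute over the first interval is 0.0824 /min in red and 0.0823 /min in ochre, a match, so I treat it as pseudo-first-order and hold the pH at what the charged acid gives.

How do the other losses compare? Mean substrate times target over other loss gives 0.0301 M in red and 0.0320 M in ochre, so about 0.0311 M: the split concentration, a reading of the first interval that puts other loss per target at mean substrate over this figure. It counts everything missing from the balance in that interval, so I use it as a rough estimate and not as a point where two rates run level. With this flask's charge in place of the mean, it estimates early target at 0.311 of the other losses.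

Where does it stand at the asked time? By this reading I estimate the fall to ochre's charge at 0.915 min. If the flask then retraces ochre, it runs 1.08 min past ochre's last reading, and ochre's late decay of 0.101 /min gives me 84.9% reacted.

The forecast says 81% and pH 3, noting “Adduct counts as reacted”, a little below my figure.

The flask gives 82.8% and pH 3.00, 2 percentage points under my reckoning.

    weak acid ⇌ conjugate base + acid, settled at all times (K = 2.50 × 10⁻⁷ M)
    weak acid + scavenger → scavenged by-product (k = 0.110 /M/s)
    substrate + weak acid ⇌ idle adduct, settled at all times (K = 76.0 /M)
    substrate → weak acid + target (k = 2.90 × 10⁻⁵ /s)
    substrate + acid → weak acid + acid + target (k = 1.40 /M/s)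
    2 substrate → homo dimer (k = 0.0130 /M/s)
    substrate + target → side product (k = 0.00850 /M/s)

With 0.25 M of substrate, the neighbouring flask has split concentration over charge at 0.124 instead of 0.311, so I expect less target. At 12.0 min it has reacted 90.2%, yet holds 23.4% target against the flask's 35.2%, and homo dimer stands at 54.8% against 35.2%.

(The earlier runs and the new flask were generated by integration with constants of no real substance, and the scatter is random.)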